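## Retrosynthetic overview
1. The last two operations unmask the phenol (O-TBS, buffered fluoride) and the distal carboxyl group (2,2,2-trichloroethyl ester, zinc), both near neutral pH.
2. Cutting the allylic ester C(=O)–O bond gives an HMG mono(trichloroethyl) ester, with its free acid on the arm that must carry the sinapyl group, and O-TBS-(Z)-sinapyl alcohol (Steglich coupling).
3. The Z-alkene comes from a Still–Gennari olefination of O-TBS-syringaldehyde followed by DIBAL-H reduction.
4. The C3 carbinol stereocentre comes from a carboxylesterase (pig liver esterase) desymmetrisation of prochiral dimethyl 3-hydroxy-3-methylglutarate. A tBu/trichloroethyl ester relay then replaces the surviving methyl ester without touching C3.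
5. No ring is formed. The only ring, the arene, is bought in syringaldehyde.

Assumption: the SMILES reads as (3R) at the carbinol carbon and (Z) at the alkene, and pig liver esterase is taken to give the (S)-half-ester of dimethyl 3-hydroxy-3-methylglutarate, the outcome long used to make (R)-mevalonolactone.

Handling note: all compounds from 15 onward are kept in amber glassware, because Z-styrenes photoisomerise. The ee is checked by chiral HPLC at the UV-active stage 19.

## Route

Step 1
Reactants: 1 3-hydroxy-3-methylpentanedioic acid (3-hydroxy-3-methylglutaric acid, achiral)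
Product: 2 dimethyl 3-hydroxy-3-methylpentanedioate (achiral; C3 prochiral)
Conditions: MeOH, H2SO4 (5 mol %), 40 °C, 16 h
Reagents that add atoms: methanol, CO
Why: Fischer esterification in excess methanol converts both carboxyl groups, and the tertiary carbinol, flanked by two electron-withdrawing CH2CO2R arms, neither ionises nor dehydrates under this mild acid catalysis.

Step 2
Reactants: 2 dimethyl 3-hydroxy-3-methylpentanedioate
Product: 4 (3S)-3-hydroxy-5-methoxy-3-methyl-5-oxopentanoic acid, via sodium carboxylate 3 (not isolated)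
Conditions: pig liver esterase (a carboxylesterase, serine hydrolase class, EC 3.1.1.1), 0.1 M phosphate buffer pH 7.5, 25 °C, pH-stat 1 M NaOH (1.0 equiv); then 2 M HCl to pH 2.5, NaCl, continuous EtOAc extraction
Reagents that add atoms: water, O
Why: In this enzymatic desymmetrisation (enantiotopic-group-selective ester hydrolysis) the chiral active site forms the acyl-enzyme from only one of the two enantiotopic CH2CO2Me arms (formally the pro-R arm), so the catalyst itself creates C3 as (S), and the anionic half-ester is not hydrolysed further.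

Step 3
Reactants: 4 (3S)-3-hydroxy-5-methoxy-3-methyl-5-oxopentanoic acid
Product: 5 1-tert-butyl 5-methyl (3R)-3-hydroxy-3-methylpentanedioate
Conditions: O-tert-butyl-N,N'-diisopropylisourea (2.5 equiv), CH2Cl2, rt, 20 h
Reagents that add atoms: O-tert-butyl-N,N'-diisopropylisourea, CC(C)N=C(OC(C)(C)C)NC(C)C
Why: Isourea O-alkylation of the carboxylic acid (protonation of the isourea, then tert-butyl transfer to the carboxylate) is neutral, spares the tertiary OH and the methyl ester and breaks no bond at C3, so the descriptor becomes (R) only because CO2tBu outranks CO2Me.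

Step 4
Reactants: 5 1-tert-butyl 5-methyl (3R)-3-hydroxy-3-methylpentanedioate
Product: 7 (3R)-5-tert-butoxy-3-hydroxy-3-methyl-5-oxopentanoic acid, via lithium carboxylate 6 (not isolated)
Conditions: LiOH·H2O (1.2 equiv), THF/H2O 3:1, 0 °C, 2 h; then cold 1 M HCl to pH 3, EtOAc
Reagents that add atoms: lithium hydroxide, [Li+].[OH-]
Why: In this chemoselective saponification (BAc2) hydroxide adds to the unhindered methyl ester while the tert-butyl ester is sterically shielded, and at 0 °C neither retro-aldol cleavage nor E1cB dehydration competes, so C3 is untouched.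

Step 5
Reactants: 7 (3R)-5-tert-butoxy-3-hydroxy-3-methyl-5-oxopentanoic acid
Product: 9 1-tert-butyl 5-(2,2,2-trichloroethyl) (3R)-3-hydroxy-3-methylpentanedioate, via O-acylisourea 8 (not isolated)
Conditions: Cl3CCH2OH (1.5 equiv), EDC·HCl (1.3 equiv), DMAP (0.1 equiv), CH2Cl2, 0 °C to rt
Reagents that add atoms: 2,2,2-trichloroethanol, OCC(Cl)(Cl)Cl
Why: In this Steglich esterification the DMAP-derived acylpyridinium ion is trapped by the primary alcohol far faster than by the hindered tertiary OH, giving an ester that is stable to acid and cleavable by zinc.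

Step 6
Reactants: 9 1-tert-butyl 5-(2,2,2-trichloroethyl) (3R)-3-hydroxy-3-methylpentanedioate
Product: 10 (3S)-3-hydroxy-3-methyl-5-oxo-5-(2,2,2-trichloroethoxy)pentanoic acid
Conditions: TFA/CH2Cl2 1:3, 0 °C to rt, 2 h; toluene co-evaporation; used promptly
Reagents that add atoms: none
Why: Acidolysis of the tert-butyl ester (AAL1, loss of isobutene) frees exactly the carboxyl group the enzyme had liberated, the trichloroethyl ester is acid-stable, the carbinol cation is too destabilised by the two carbonyl arms to form, and C3 keeps its geometry while reading (S) again by CIP ranking.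

Step 7
Reactants: 11 syringaldehyde (4-hydroxy-3,5-dimethoxybenzaldehyde)
Product: 12 4-[(tert-butyldimethylsilyl)oxy]-3,5-dimethoxybenzaldehyde
Conditions: TBSCl (1.3 equiv), imidazole (2.5 equiv), DMF, rt, 16 h
Reagents that add atoms: tert-butyldimethylsilyl chloride, CC(C)(C)[Si](C)(C)Cl
Why: Imidazole-promoted silylation masks the phenol against the later base, hydride and acylation steps with a group that buffered fluoride removes.

Step 8
Reactants: 12 4-[(tert-butyldimethylsilyl)oxy]-3,5-dimethoxybenzaldehyde; 13 methyl bis(2,2,2-trifluoroethyl)phosphonoacetate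
Product: 15 methyl (2Z)-3-{4-[(tert-butyldimethylsilyl)oxy]-3,5-dimethoxyphenyl}prop-2-enoate, via potassium phosphonate carbanion 14 (not isolated)
Conditions: 13 (1.2 equiv), KHMDS (1.15 equiv), 18-crown-6 (3 equiv), THF, −78 °C; then 12, −78 °C, 2 h; aq NH4Cl; chromatography
Reagents that add atoms: 13 methyl bis(2,2,2-trifluoroethyl)phosphonoacetate, COC(=O)CP(=O)(OCC(F)(F)F)OCC(F)(F)F
Why: In the Still–Gennari variant of the Horner–Wadsworth–Emmons reaction the electron-poor phosphonate and the crown-dissociated potassium ion make elimination of the kinetic adduct faster than its reversal, so the (Z)-enoate dominates (usually >15:1) and the minor E-isomer is removed on silica.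

Step 9
Reactants: 15 methyl (2Z)-3-{4-[(tert-butyldimethylsilyl)oxy]-3,5-dimethoxyphenyl}prop-2-enoate
Product: 17 (2Z)-3-{4-[(tert-butyldimethylsilyl)oxy]-3,5-dimethoxyphenyl}prop-2-en-1-ol, via Z-enal 16 (not isolated)
Conditions: DIBAL-H (2.5 equiv), CH2Cl2, −78 °C, 2 h; aq Rochelle salt
Reagents that add atoms: none
Why: DIBAL-H 1,2-reduction takes the enoate through the aldehyde to the allylic alcohol at low temperature, and because hydride adds only to C=O, the Z-geometry and the aryl silyl ether are retained.

Step 10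
Reactants: 10 (3S)-3-hydroxy-3-methyl-5-oxo-5-(2,2,2-trichloroethoxy)pentanoic acid (1.15 equiv); 17 (2Z)-3-{4-[(tert-butyldimethylsilyl)oxy]-3,5-dimethoxyphenyl}prop-2-en-1-ol
Product: 19 1-[(2Z)-3-{4-[(tert-butyldimethylsilyl)oxy]-3,5-dimethoxyphenyl}prop-2-en-1-yl] 5-(2,2,2-trichloroethyl) (3S)-3-hydroxy-3-methylpentanedioate, via O-acylisourea 18 (not isolated)
Conditions: EDC·HCl (1.5 equiv), then DMAP (0.2 equiv), CH2Cl2, 0 °C to rt, dark
Reagents that add atoms: none
Why: The Steglich esterification makes only the acyl C–O bond, so the allylic C–O bond, the Z-alkene and C3 are not involved, the primary allylic OH outcompetes the tertiary OH, and any leakage through the achiral cyclic anhydride gives only acidic by-products that are washed away from neutral 19.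

Step 11
Reactants: 19 the TBS-protected mixed diester
Product: 20 1-[(2Z)-3-(4-hydroxy-3,5-dimethoxyphenyl)prop-2-en-1-yl] 5-(2,2,2-trichloroethyl) (3S)-3-hydroxy-3-methylpentanedioate
Conditions: TBAF (1.1 equiv)/AcOH (1.5 equiv) premixed, THF, 0 °C, 30 min, dark
Reagents that add atoms: none
Why: Fluoride-induced desilylation of the aryl silyl ether is driven by Si–F bond formation, and the acetic acid buffer protonates the phenoxide at once, so it can neither expel the carboxylate as a vinylogous quinone methide nor attack either ester.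

Step 12
Reactants: 20 the free-phenol mixed diester
Product: 22 (3R)-3-hydroxy-5-{[(2Z)-3-(4-hydroxy-3,5-dimethoxyphenyl)prop-2-en-1-yl]oxy}-3-methyl-5-oxopentanoic acid (target), via zinc carboxylate 21 (not isolated)
Conditions: activated Zn dust (15 equiv), THF/1 M aq NH4OAc 4:1, rt, 1–2 h, dark; filter (Celite); cold 0.5 M HCl to pH 3–4, EtOAc; C18 chromatography
Reagents that add atoms: none
Why: Reductive fragmentation of the trichloroethyl ester (zinc insertion into C–Cl, then β-elimination of the carboxylate) runs at about pH 7, where the allylic ester, the Z-styrene, the phenol and the tertiary alcohol are inert, and with the distal arm now CO2H the unchanged C3 reads (R) as in the target.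

## Compound list
1 | 3-hydroxy-3-methylpentanedioic acid | CC(O)(CC(=O)O)CC(=O)O | starting material
2 | dimethyl 3-hydroxy-3-methylpentanedioate | COC(=O)CC(C)(O)CC(=O)OC | intermediate
3 | sodium (3S)-3-hydroxy-5-methoxy-3-methyl-5-oxopentanoate (formed in the flask, not isolated) | [Na+].[O-]C(=O)C[C@](C)(O)CC(=O)OC | intermediate
4 | (3S)-3-hydroxy-5-methoxy-3-methyl-5-oxopentanoic acid | OC(=O)C[C@](C)(O)CC(=O)OC | intermediate
5 | 1-tert-butyl 5-methyl (3R)-3-hydroxy-3-methylpentanedioate | CC(C)(C)OC(=O)C[C@](C)(O)CC(=O)OC | intermediate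
6 | lithium (3R)-5-tert-butoxy-3-hydroxy-3-methyl-5-oxopentanoate (not isolated) | [Li+].CC(C)(C)OC(=O)C[C@](C)(O)CC(=O)[O-] | intermediate
7 | (3R)-5-tert-butoxy-3-hydroxy-3-methyl-5-oxopentanoic acid | CC(C)(C)OC(=O)C[C@](C)(O)CC(=O)O | intermediate
8 | (3S)-O-acylisourea from 7 and EDC (not isolated) | CC(C)(C)OC(=O)C[C@](C)(O)CC(=O)OC(=NCC)NCCCN(C)C | intermediate
9 | 1-tert-butyl 5-(2,2,2-trichloroethyl) (3R)-3-hydroxy-3-methylpentanedioate | CC(C)(C)OC(=O)C[C@](C)(O)CC(=O)OCC(Cl)(Cl)Cl | intermediate
10 | (3S)-3-hydroxy-3-methyl-5-oxo-5-(2,2,2-trichloroethoxy)pentanoic acid | OC(=O)C[C@](C)(O)CC(=O)OCC(Cl)(Cl)Cl | intermediate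
11 | syringaldehyde (4-hydroxy-3,5-dimethoxybenzaldehyde) | COc1cc(C=O)cc(OC)c1O | starting material
12 | 4-[(tert-butyldimethylsilyl)oxy]-3,5-dimethoxybenzaldehyde | COc1cc(C=O)cc(OC)c1O[Si](C)(C)C(C)(C)C | intermediate
13 | methyl bis(2,2,2-trifluoroethyl)phosphonoacetate | COC(=O)CP(=O)(OCC(F)(F)F)OCC(F)(F)F | starting material
14 | potassium carbanion of 13 (not isolated) | [K+].COC(=O)[CH-]P(=O)(OCC(F)(F)F)OCC(F)(F)F | intermediate
15 | methyl (2Z)-3-{4-[(tert-butyldimethylsilyl)oxy]-3,5-dimethoxyphenyl}prop-2-enoate | COC(=O)/C=C\c1cc(OC)c(O[Si](C)(C)C(C)(C)C)c(OC)c1 | intermediate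
16 | (2Z)-3-{4-[(tert-butyldimethylsilyl)oxy]-3,5-dimethoxyphenyl}prop-2-enal (not isolated) | O=C/C=C\c1cc(OC)c(O[Si](C)(C)C(C)(C)C)c(OC)c1 | intermediate
17 | (2Z)-3-{4-[(tert-butyldimethylsilyl)oxy]-3,5-dimethoxyphenyl}prop-2-en-1-ol | OC/C=C\c1cc(OC)c(O[Si](C)(C)C(C)(C)C)c(OC)c1 | intermediate
18 | (3R)-O-acylisourea from 10 and EDC (not isolated) | CCN=C(NCCCN(C)C)OC(=O)C[C@](C)(O)CC(=O)OCC(Cl)(Cl)Cl | intermediate
19 | 1-[(2Z)-3-{4-[(tert-butyldimethylsilyl)oxy]-3,5-dimethoxyphenyl}prop-2-en-1-yl] 5-(2,2,2-trichloroethyl) (3S)-3-hydroxy-3-methylpentanedioate | COc1cc(/C=C\COC(=O)C[C@](C)(O)CC(=O)OCC(Cl)(Cl)Cl)cc(OC)c1O[Si](C)(C)C(C)(C)C | intermediate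
20 | 1-[(2Z)-3-(4-hydroxy-3,5-dimethoxyphenyl)prop-2-en-1-yl] 5-(2,2,2-trichloroethyl) (3S)-3-hydroxy-3-methylpentanedioate | COc1cc(/C=C\COC(=O)C[C@](C)(O)CC(=O)OCC(Cl)(Cl)Cl)cc(OC)c1O | intermediate
21 | chlorozinc (3R)-carboxylate of the target (not isolated) | COc1cc(/C=C\COC(=O)C[C@](C)(O)CC(=O)[O-])cc(OC)c1O.[Zn+2].[Cl-] | intermediate
22 | (3R)-3-hydroxy-5-{[(2Z)-3-(4-hydroxy-3,5-dimethoxyphenyl)prop-2-en-1-yl]oxy}-3-methyl-5-oxopentanoic acid | COc1cc(/C=C\COC(=O)C[C@](C)(O)CC(=O)O)cc(OC)c1O | target

## Count and risks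
Total steps: 12. Longest linear sequence: 9 (steps 1–6, then 10–12). The arene branch (steps 7–9) joins at step 10.

**Step 2 (esterase desymmetrisation).** The risks are batch-dependent ee and recovery of a very water-soluble half-ester.
- The fallback sets out from 1 and comes back at 4.
- Compound 1 is dehydrated with DCC in acetone to 3-hydroxy-3-methylglutaric anhydride F1.
- This prochiral anhydride is opened with methanol (3 equiv) in MTBE at rt over an immobilised triacylglycerol lipase (lipase class, EC 3.1.1.3).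
- The lipase is chosen from a small screen for acyl-enzyme formation at the pro-S carbonyl, so that the methyl ester ends on that arm and 4 results.
- This replaces aqueous diester hydrolysis by an acyl transfer in organic solvent, so no water extraction is needed. The sense of opening is verified by reducing a sample to mevalonolactone.

**Step 10 (Steglich coupling).** The risks are side reactions of the activated β-hydroxy acid, such as N-acylurea formation or leakage to the cyclic anhydride.
- The fallback sets out from 10 and 17 and comes back at 19.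
- The alcohol is activated instead of the acid by a Mitsunobu esterification (PPh3, DIAD, toluene/THF, −20 to 0 °C).
- The carboxylate of 10 displaces the primary oxyphosphonium group by SN2, the Z-alkene is retained, and the tertiary OH is inert.
- This fallback makes no new compound (F0).

**Step 12 (zinc cleavage on the free-phenol Z-sinapyl ester).** The risks are Zn(II)-assisted ionisation towards a quinone methide and Z-to-E drift.
- The fallback sets out from 12 and 10 and comes back at 22. The labile Z-cinnamyl ester is created last.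
- Corey–Fuchs olefination of 12 (CBr4, PPh3, CH2Cl2, 0 °C) gives tert-butyl[4-(2,2-dibromoethenyl)-2,6-dimethoxyphenoxy]dimethylsilane F2.
- n-BuLi (2.2 equiv, THF, −78 °C) followed by paraformaldehyde gives 3-{4-[(tert-butyldimethylsilyl)oxy]-3,5-dimethoxyphenyl}prop-2-yn-1-ol F3.
- EDC/DMAP coupling with 10 gives the (3S)-propargylic trichloroethyl diester F4.
- Buffered TBAF/AcOH gives the (3S)-free-phenol propargylic diester F5.
- Zn/aq NH4OAc gives the (3R)-alkynyl acid F6.
- Lindlar semihydrogenation (H2 1 atm, Pd/CaCO3–Pb, quinoline, EtOAc, stopped at 1.0 equiv H2) delivers 22 by syn addition.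

## Further compounds
F1 | step 2 | 3-hydroxy-3-methylglutaric anhydride (4-hydroxy-4-methyloxane-2,6-dione) | CC1(O)CC(=O)OC(=O)C1
F0 | step 10 | none | none
F2 | step 12 | tert-butyl[4-(2,2-dibromoethenyl)-2,6-dimethoxyphenoxy]dimethylsilane | COc1cc(C=C(Br)Br)cc(OC)c1O[Si](C)(C)C(C)(C)C
F3 | step 12 | 3-{4-[(tert-butyldimethylsilyl)oxy]-3,5-dimethoxyphenyl}prop-2-yn-1-ol | COc1cc(C#CCO)cc(OC)c1O[Si](C)(C)C(C)(C)C
F4 | step 12 | 1-(3-{4-[(tert-butyldimethylsilyl)oxy]-3,5-dimethoxyphenyl}prop-2-yn-1-yl) 5-(2,2,2-trichloroethyl) (3S)-3-hydroxy-3-methylpentanedioate | COc1cc(C#CCOC(=O)C[C@](C)(O)CC(=O)OCC(Cl)(Cl)Cl)cc(OC)c1O[Si](C)(C)C(C)(C)C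
F5 | step 12 | 1-[3-(4-hydroxy-3,5-dimethoxyphenyl)prop-2-yn-1-yl] 5-(2,2,2-trichloroethyl) (3S)-3-hydroxy-3-methylpentanedioate | COc1cc(C#CCOC(=O)C[C@](C)(O)CC(=O)OCC(Cl)(Cl)Cl)cc(OC)c1O
F6 | step 12 | (3R)-3-hydroxy-5-{[3-(4-hydroxy-3,5-dimethoxyphenyl)prop-2-yn-1-yl]oxy}-3-methyl-5-oxopentanoic acid | COc1cc(C#CCOC(=O)C[C@](C)(O)CC(=O)O)cc(OC)c1O
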